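## Retrosynthetic overview

1. The target comes from its aryl TIPS ether by fluoride; the dienone with its quaternary C–OMe centre comes from oxidative dearomatisation (PhI(OAc)2/MeOH) of a 2‑allyl‑5‑methoxy‑4‑alkylphenol.
2. The allyl group comes from ortho‑bromination of that phenol followed by Stille allylation.
3. The (R)‑1,2‑diarylpropane comes from a syn‑aldol adduct by two deoxygenations: auxiliary carbonyl → CH2OH → CH2OTs → CH3, and benzylic OH → OAc → H.
4. Key C7–C8 bond: intermolecular Evans boron aldol between an arylacetyl oxazolidinone (from 2,4‑dihydroxyacetophenone) and O‑TIPS‑vanillin; it sets C8.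
5. No ring is constructed: the dienone ring is the dearomatised resorcinol ring of 2,4‑dihydroxyacetophenone and the guaiacyl ring is that of vanillin.

Assumption: simple reagents (BnBr, MeI, TIPSCl, TsCl, NBS, allyltributylstannane and the like) are not numbered and appear with SMILES under "Reagents that add atoms". C7 is the benzylic CH2 and C8 the CH(CH3) of the side chain.

## Route

Step 1
Reactants: 1 1-(2,4-dihydroxyphenyl)ethan-1-one
Product: 2 1-[4-(benzyloxy)-2-hydroxyphenyl]ethan-1-one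
Conditions: BnBr (1.05 eq), K2CO3, acetone, reflux
Reagents that add atoms: benzyl bromide, BrCc1ccccc1
Why: Williamson etherification is selective for the 4‑OH because the 2‑OH is tied up in a strong hydrogen bond to the acetyl carbonyl.

Step 2
Reactants: 2 1-[4-(benzyloxy)-2-hydroxyphenyl]ethan-1-one
Product: 3 1-[4-(benzyloxy)-2-methoxyphenyl]ethan-1-one
Conditions: MeI (excess), K2CO3, DMF, 50 °C
Reagents that add atoms: iodomethane, CI
Why: Williamson O‑methylation of the remaining chelated phenol under slightly forcing conditions installs the methoxy group that ends up on the enol‑ether carbon of the dienone.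

Step 3
Reactants: 3 1-[4-(benzyloxy)-2-methoxyphenyl]ethan-1-one
Product: 4 2-[4-(benzyloxy)-2-methoxyphenyl]-1-(morpholin-4-yl)ethane-1-thione
Conditions: S8, morpholine, 130 °C
Reagents that add atoms: sulfur, S1SSSSSSS1; morpholine, C1COCCN1
Why: The Willgerodt–Kindler reaction moves the oxidised carbon to the chain terminus and turns the aryl methyl ketone into the arylthioacetamide while the aryl ethers are inert.

Step 4
Reactants: 4 2-[4-(benzyloxy)-2-methoxyphenyl]-1-(morpholin-4-yl)ethane-1-thione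
Product: 5 2-[4-(benzyloxy)-2-methoxyphenyl]acetic acid
Conditions: NaOH, EtOH/H2O, reflux; then HCl
Reagents that add atoms: sodium hydroxide, [Na+].[OH-]; water, O
Why: Alkaline thioamide hydrolysis is the standard second stage of the Willgerodt–Kindler sequence, and benzyl and methyl aryl ethers survive hot hydroxide.

Step 5
Reactants: 5 2-[4-(benzyloxy)-2-methoxyphenyl]acetic acid; 6 (4S)-4-benzyl-1,3-oxazolidin-2-one
Product: 8 (4S)-4-benzyl-3-{[4-(benzyloxy)-2-methoxyphenyl]acetyl}-1,3-oxazolidin-2-one, via mixed pivalic anhydride 7 (not isolated)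
Conditions: PivCl, Et3N, THF, −20 °C; then 6, LiCl, rt
Reagents that add atoms: none
Why: N‑Acylation of the Evans auxiliary through the mixed anhydride (LiCl/Et3N protocol) is mild enough to avoid ketene formation from the arylacetic acid.

Step 6
Reactants: 9 4-hydroxy-3-methoxybenzaldehyde (vanillin)
Product: 10 3-methoxy-4-[(triisopropylsilyl)oxy]benzaldehyde
Conditions: TIPSCl, imidazole, DMF, rt
Reagents that add atoms: chlorotri(propan-2-yl)silane, CC(C)[Si](Cl)(C(C)C)C(C)C
Why: Phenol silylation gives an aryl TIPS ether that tolerates the boron aldol, hydride, Pd/H2, Stille and iodine(III) steps and is removable by fluoride at the end.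

Step 7 (key step)
Reactants: 8 (4S)-4-benzyl-3-{[4-(benzyloxy)-2-methoxyphenyl]acetyl}-1,3-oxazolidin-2-one; 10 3-methoxy-4-[(triisopropylsilyl)oxy]benzaldehyde
Product: 13 (4S)-4-benzyl-3-[(2S,3S)-2-[4-(benzyloxy)-2-methoxyphenyl]-3-hydroxy-3-{3-methoxy-4-[(triisopropylsilyl)oxy]phenyl}propanoyl]-1,3-oxazolidin-2-one, via Z-dibutylboron enolate 11 (not isolated), via dibutylboron aldolate 12 (not isolated)
Conditions: Bu2BOTf, iPr2NEt, CH2Cl2, 0 °C; 10, −78 → 0 °C; pH 7 buffer, MeOH, H2O2, 0 °C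
Reagents that add atoms: none
Why: In this Evans syn‑aldol reaction the Z‑boron enolate reacts through a Zimmerman–Traxler chair in which the (S)‑benzyl group blocks one enolate face, setting C8 (2S here, which is R in the target after the carbonyl becomes CH3) and the later‑removed C7 carbinol.

Step 8
Reactants: 13 the aldol adduct
Product: 14 (1S,2R)-2-[4-(benzyloxy)-2-methoxyphenyl]-1-{3-methoxy-4-[(triisopropylsilyl)oxy]phenyl}propane-1,3-diol
Conditions: LiBH4, MeOH (1 eq), THF, 0 °C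
Reagents that add atoms: none
Why: Reductive cleavage of the N‑acyl oxazolidinone with LiBH4 gives the primary alcohol and returns auxiliary 6 under cold, weakly basic conditions that do not epimerise the α‑aryl centre.

Step 9
Reactants: 14 the 1,3-diol
Product: 15 (2R,3S)-2-[4-(benzyloxy)-2-methoxyphenyl]-3-hydroxy-3-{3-methoxy-4-[(triisopropylsilyl)oxy]phenyl}propyl 4-methylbenzenesulfonate
Conditions: TsCl (1.05 eq), Et3N, DMAP (cat.), CH2Cl2, 0 °C
Reagents that add atoms: 4-methylbenzenesulfonyl chloride, Cc1ccc(cc1)S(Cl)(=O)=O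
Why: Sulfonylation is selective for the unhindered primary alcohol over the hindered secondary benzylic one.

Step 10
Reactants: 15 the primary tosylate
Product: 16 (1S,2S)-2-[4-(benzyloxy)-2-methoxyphenyl]-1-{3-methoxy-4-[(triisopropylsilyl)oxy]phenyl}propan-1-ol
Conditions: LiEt3BH (3 eq), THF, 0 °C → rt
Reagents that add atoms: none
Why: SN2 displacement of the primary tosylate by Super‑Hydride converts CH2OTs into the C8 methyl without touching any bond at C8, the neighbouring hydroxyl being held as a weakly nucleophilic borate alkoxide.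

Step 11
Reactants: 16 the secondary benzylic alcohol
Product: 17 (1S,2S)-2-[4-(benzyloxy)-2-methoxyphenyl]-1-{3-methoxy-4-[(triisopropylsilyl)oxy]phenyl}propyl acetate
Conditions: Ac2O, Et3N, DMAP (cat.), CH2Cl2, rt
Reagents that add atoms: acetic anhydride, CC(=O)OC(C)=O
Why: Acetylation makes the benzylic oxygen cleavable by neutral hydrogenolysis, avoiding acid‑promoted elimination to a stilbene that would erase C8.

Step 12
Reactants: 17 the benzylic acetate
Product: 18 3-methoxy-4-[(2R)-1-{3-methoxy-4-[(triisopropylsilyl)oxy]phenyl}propan-2-yl]phenol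
Conditions: H2 (1 atm), 10% Pd/C, EtOAc/EtOH, rt
Reagents that add atoms: none
Why: Palladium‑catalysed hydrogenolysis cleaves the benzylic C–OAc bond (C7 becomes CH2) and the benzyl ether in one operation, while the aryl TIPS ether and C8 are not involved.

Step 13
Reactants: 18 the free phenol
Product: 19 2-bromo-5-methoxy-4-[(2R)-1-{3-methoxy-4-[(triisopropylsilyl)oxy]phenyl}propan-2-yl]phenol
Conditions: NBS (1.0 eq), CH2Cl2, −78 → −20 °C, dark
Reagents that add atoms: N-bromosuccinimide, O=C1CCC(=O)N1Br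
Why: Electrophilic aromatic bromination goes ortho to OH and para to OMe because the para position is blocked and the position between the two oxygens is hindered, and the silylated guaiacyl ring is far less nucleophilic.

Step 14
Reactants: 19 the bromophenol
Product: 20 5-methoxy-4-[(2R)-1-{3-methoxy-4-[(triisopropylsilyl)oxy]phenyl}propan-2-yl]-2-(prop-2-en-1-yl)phenol
Conditions: allylSnBu3 (1.5 eq), Pd(PPh3)4 (5 mol %), toluene, 100 °C
Reagents that add atoms: allyltributylstannane, C=CC[Sn](CCCC)(CCCC)CCCC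
Why: Stille cross‑coupling transfers the allyl group under neutral, fluoride‑free conditions that tolerate the free phenol and the TIPS ether.

Step 15
Reactants: 20 the allylphenol
Product: 21 (4S)-4,5-dimethoxy-4-[(2R)-1-{3-methoxy-4-[(triisopropylsilyl)oxy]phenyl}propan-2-yl]-2-(prop-2-en-1-yl)cyclohexa-2,5-dien-1-one
Conditions: PhI(OAc)2 (1.1 eq), MeOH, 0 °C; chromatography
Reagents that add atoms: methanol, CO
Why: In this iodine(III) oxidative dearomatisation methanol adds to the alkyl‑bearing para carbon to give the cross‑conjugated 4‑methoxy dienone, but the quaternary centre forms under only weak 1,2‑induction from C8 (expect roughly 1:1 to 2:1, either sense), so the 4S isomer is obtained by separation from its 4‑epimer.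

Step 16
Reactants: 21 the TIPS-protected dienone
Product: 22 (4S)-4-[(2R)-1-(4-hydroxy-3-methoxyphenyl)propan-2-yl]-4,5-dimethoxy-2-(prop-2-en-1-yl)cyclohexa-2,5-dien-1-one (CNP0370214.1)
Conditions: TBAF (1.1 eq), AcOH (1.2 eq), THF, 0 °C
Reagents that add atoms: none
Why: Acetic‑acid‑buffered fluoride desilylation frees the phenol without harming the dienone and vinylogous ester and without touching either stereocentre.

## Compound list

1 | 1-(2,4-dihydroxyphenyl)ethan-1-one | CC(=O)c1ccc(O)cc1O | starting material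
2 | 1-[4-(benzyloxy)-2-hydroxyphenyl]ethan-1-one | CC(=O)c1ccc(OCc2ccccc2)cc1O | intermediate
3 | 1-[4-(benzyloxy)-2-methoxyphenyl]ethan-1-one | CC(=O)c1ccc(OCc2ccccc2)cc1OC | intermediate
4 | 2-[4-(benzyloxy)-2-methoxyphenyl]-1-(morpholin-4-yl)ethane-1-thione | S=C(Cc1ccc(OCc2ccccc2)cc1OC)N1CCOCC1 | intermediate
5 | 2-[4-(benzyloxy)-2-methoxyphenyl]acetic acid | OC(=O)Cc1ccc(OCc2ccccc2)cc1OC | intermediate
6 | (4S)-4-benzyl-1,3-oxazolidin-2-one | O=C1OC[C@H](Cc2ccccc2)N1 | starting material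
7 | [4-(benzyloxy)-2-methoxyphenyl]acetic pivalic anhydride | CC(C)(C)C(=O)OC(=O)Cc1ccc(OCc2ccccc2)cc1OC | intermediate
8 | (4S)-4-benzyl-3-{[4-(benzyloxy)-2-methoxyphenyl]acetyl}-1,3-oxazolidin-2-one | O=C1OC[C@H](Cc2ccccc2)N1C(=O)Cc1ccc(OCc2ccccc2)cc1OC | intermediate
9 | 4-hydroxy-3-methoxybenzaldehyde (vanillin) | O=Cc1ccc(O)c(OC)c1 | starting material
10 | 3-methoxy-4-[(triisopropylsilyl)oxy]benzaldehyde | O=Cc1ccc(O[Si](C(C)C)(C(C)C)C(C)C)c(OC)c1 | intermediate
11 | Z-dibutylboron enolate of 8 | O=C1OC[C@H](Cc2ccccc2)N1/C(OB(CCCC)CCCC)=C/c1ccc(OCc2ccccc2)cc1OC | intermediate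
12 | dibutylboron aldolate of 13 | O=C1OC[C@H](Cc2ccccc2)N1C(=O)[C@@H](c1ccc(OCc2ccccc2)cc1OC)[C@H](OB(CCCC)CCCC)c1ccc(O[Si](C(C)C)(C(C)C)C(C)C)c(OC)c1 | intermediate
13 | (4S)-4-benzyl-3-[(2S,3S)-2-[4-(benzyloxy)-2-methoxyphenyl]-3-hydroxy-3-{3-methoxy-4-[(triisopropylsilyl)oxy]phenyl}propanoyl]-1,3-oxazolidin-2-one | O=C1OC[C@H](Cc2ccccc2)N1C(=O)[C@@H](c1ccc(OCc2ccccc2)cc1OC)[C@H](O)c1ccc(O[Si](C(C)C)(C(C)C)C(C)C)c(OC)c1 | intermediate
14 | (1S,2R)-2-[4-(benzyloxy)-2-methoxyphenyl]-1-{3-methoxy-4-[(triisopropylsilyl)oxy]phenyl}propane-1,3-diol | OC[C@@H](c1ccc(OCc2ccccc2)cc1OC)[C@H](O)c1ccc(O[Si](C(C)C)(C(C)C)C(C)C)c(OC)c1 | intermediate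
15 | (2R,3S)-2-[4-(benzyloxy)-2-methoxyphenyl]-3-hydroxy-3-{3-methoxy-4-[(triisopropylsilyl)oxy]phenyl}propyl 4-methylbenzenesulfonate | Cc1ccc(cc1)S(=O)(=O)OC[C@@H](c1ccc(OCc2ccccc2)cc1OC)[C@H](O)c1ccc(O[Si](C(C)C)(C(C)C)C(C)C)c(OC)c1 | intermediate
16 | (1S,2S)-2-[4-(benzyloxy)-2-methoxyphenyl]-1-{3-methoxy-4-[(triisopropylsilyl)oxy]phenyl}propan-1-ol | C[C@@H](c1ccc(OCc2ccccc2)cc1OC)[C@H](O)c1ccc(O[Si](C(C)C)(C(C)C)C(C)C)c(OC)c1 | intermediate
17 | (1S,2S)-2-[4-(benzyloxy)-2-methoxyphenyl]-1-{3-methoxy-4-[(triisopropylsilyl)oxy]phenyl}propyl acetate | C[C@@H](c1ccc(OCc2ccccc2)cc1OC)[C@H](OC(C)=O)c1ccc(O[Si](C(C)C)(C(C)C)C(C)C)c(OC)c1 | intermediate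
18 | 3-methoxy-4-[(2R)-1-{3-methoxy-4-[(triisopropylsilyl)oxy]phenyl}propan-2-yl]phenol | C[C@@H](c1ccc(O)cc1OC)Cc1ccc(O[Si](C(C)C)(C(C)C)C(C)C)c(OC)c1 | intermediate
19 | 2-bromo-5-methoxy-4-[(2R)-1-{3-methoxy-4-[(triisopropylsilyl)oxy]phenyl}propan-2-yl]phenol | C[C@@H](c1cc(Br)c(O)cc1OC)Cc1ccc(O[Si](C(C)C)(C(C)C)C(C)C)c(OC)c1 | intermediate
20 | 5-methoxy-4-[(2R)-1-{3-methoxy-4-[(triisopropylsilyl)oxy]phenyl}propan-2-yl]-2-(prop-2-en-1-yl)phenol | C=CCc1cc([C@H](C)Cc2ccc(O[Si](C(C)C)(C(C)C)C(C)C)c(OC)c2)c(OC)cc1O | intermediate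
21 | (4S)-4,5-dimethoxy-4-[(2R)-1-{3-methoxy-4-[(triisopropylsilyl)oxy]phenyl}propan-2-yl]-2-(prop-2-en-1-yl)cyclohexa-2,5-dien-1-one | C=CCC1=C[C@@](OC)([C@H](C)Cc2ccc(O[Si](C(C)C)(C(C)C)C(C)C)c(OC)c2)C(OC)=CC1=O | intermediate
22 | (4S)-4-[(2R)-1-(4-hydroxy-3-methoxyphenyl)propan-2-yl]-4,5-dimethoxy-2-(prop-2-en-1-yl)cyclohexa-2,5-dien-1-one | C=CCC1=C[C@@](OC)([C@H](C)Cc2ccc(O)c(OC)c2)C(OC)=CC1=O | target

## Step count and risks

Total steps: 16. Longest linear sequence: 15 (steps 1–5 and 7–16); the vanillin branch is one step (step 6).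

The three steps most likely to fail:

1. Step 15 (dearomatisation). The quaternary centre is formed with little facial bias, and some ortho attack at the allyl‑bearing carbon is possible. The fallback sets out from 20 and comes back at 21. Oxidise 20 with PhI(OCOCF3)2 in MeCN/H2O at 0 °C so that water is the nucleophile, giving the 4‑hydroxy dienone (p‑quinol) F1, whose diastereomers are separated. Then methylate the tertiary hydroxyl (MeI, Ag2O, CH2Cl2, rt, dark) to reach 21. In either variant the unwanted (4R)‑epimer of 21 F2 is reduced with Zn dust in AcOH back to phenol 20 and oxidised again, so material is recycled rather than lost.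

2. Step 7 (aldol). A hindered α‑aryl boron enolate meets an electron‑rich, weakly electrophilic aldehyde, and the adduct can undergo retro‑aldol on work‑up. The fallback sets out from 5 and 10 and comes back at 18. A Perkin‑type aldol condensation (Ac2O, Et3N, 100 °C) gives the (E)‑2,3‑diarylacrylic acid F3. Enantioselective hydrogenation (chiral Ir–spiro‑phosphine‑oxazoline or Ru–BINAP catalyst, antipode chosen for the 2R acid, H2, MeOH, Et3N) gives the (2R)‑2,3‑diarylpropanoic acid F4. BH3·THF reduces this to the (2R)‑2,3‑diarylpropan‑1‑ol F5, TsCl/pyridine gives the primary tosylate F6, and LiEt3BH gives the benzyl ether of 18 F7. H2 over Pd/C then removes the benzyl group to give 18. This variant never carries oxygen at C7.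

3. Step 14 (Stille allylation). Oxidative addition into an electron‑rich ortho‑bromophenol is slow, and the allyl group can isomerise to propenyl. The fallback sets out from 18 and comes back at 20. O‑Allylation (allyl bromide, K2CO3, acetone, reflux) gives the aryl allyl ether F8. Aromatic Claisen rearrangement (N,N‑diethylaniline, 190 °C) moves the allyl group mainly to the ortho carbon para to the methoxy group, giving 20; the minor isomer with allyl between the two oxygens is removed by chromatography.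

## Further compounds

F1 | step 15 | (4S)-4-hydroxy-5-methoxy-4-[(2R)-1-{3-methoxy-4-[(triisopropylsilyl)oxy]phenyl}propan-2-yl]-2-(prop-2-en-1-yl)cyclohexa-2,5-dien-1-one | C=CCC1=C[C@@](O)([C@H](C)Cc2ccc(O[Si](C(C)C)(C(C)C)C(C)C)c(OC)c2)C(OC)=CC1=O
F2 | step 15 | (4R)-4,5-dimethoxy-4-[(2R)-1-{3-methoxy-4-[(triisopropylsilyl)oxy]phenyl}propan-2-yl]-2-(prop-2-en-1-yl)cyclohexa-2,5-dien-1-one | C=CCC1=C[C@](OC)([C@H](C)Cc2ccc(O[Si](C(C)C)(C(C)C)C(C)C)c(OC)c2)C(OC)=CC1=O
F3 | step 7 | (2E)-2-[4-(benzyloxy)-2-methoxyphenyl]-3-{3-methoxy-4-[(triisopropylsilyl)oxy]phenyl}prop-2-enoic acid | OC(=O)/C(c1ccc(OCc2ccccc2)cc1OC)=C/c1ccc(O[Si](C(C)C)(C(C)C)C(C)C)c(OC)c1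
F4 | step 7 | (2R)-2-[4-(benzyloxy)-2-methoxyphenyl]-3-{3-methoxy-4-[(triisopropylsilyl)oxy]phenyl}propanoic acid | OC(=O)[C@@H](c1ccc(OCc2ccccc2)cc1OC)Cc1ccc(O[Si](C(C)C)(C(C)C)C(C)C)c(OC)c1
F5 | step 7 | (2R)-2-[4-(benzyloxy)-2-methoxyphenyl]-3-{3-methoxy-4-[(triisopropylsilyl)oxy]phenyl}propan-1-ol | OC[C@@H](c1ccc(OCc2ccccc2)cc1OC)Cc1ccc(O[Si](C(C)C)(C(C)C)C(C)C)c(OC)c1
F6 | step 7 | (2R)-2-[4-(benzyloxy)-2-methoxyphenyl]-3-{3-methoxy-4-[(triisopropylsilyl)oxy]phenyl}propyl 4-methylbenzenesulfonate | Cc1ccc(cc1)S(=O)(=O)OC[C@@H](c1ccc(OCc2ccccc2)cc1OC)Cc1ccc(O[Si](C(C)C)(C(C)C)C(C)C)c(OC)c1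
F7 | step 7 | 4-(benzyloxy)-2-methoxy-1-[(2R)-1-{3-methoxy-4-[(triisopropylsilyl)oxy]phenyl}propan-2-yl]benzene | C[C@@H](c1ccc(OCc2ccccc2)cc1OC)Cc1ccc(O[Si](C(C)C)(C(C)C)C(C)C)c(OC)c1
F8 | step 14 | 2-methoxy-1-[(2R)-1-{3-methoxy-4-[(triisopropylsilyl)oxy]phenyl}propan-2-yl]-4-(prop-2-en-1-yloxy)benzene | C=CCOc1ccc([C@H](C)Cc2ccc(O[Si](C(C)C)(C(C)C)C(C)C)c(OC)c2)c(OC)c1
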